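**Retrosynthetic overview**
- The enal side chain is added last: C5–H borylation of the finished 7-methoxy-2,3-dihydrobenzofuran core, then an oxidative Heck reaction with acrolein.
- The core comes from a gold-catalysed furan–yne benzannulation of a furan-tethered ethynyl ether. The oxygenated benzene ring and the dihydrofuran ring form in the same operation; the furan oxygen becomes the C7 oxygen and the ynol ether oxygen becomes O1.
- The ethynyl ether comes from a syn-1,3-diol monosilyl ether, with trichloroethylene as the two-carbon alkyne source.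
- The diol comes from an Evans syn-aldol of an N-(2-furylacetyl)oxazolidinone with veratraldehyde. This sets C2 and C3 before any ring of the core exists.
- Ring order: the veratryl ring is bought; the benzofuran benzene ring and the dihydrofuran ring are then made together.

Assumption: 2-(furan-2-yl)acetic acid, (R)-4-benzyloxazolidin-2-one and veratraldehyde are bought; the target is the (2R,3S) trans isomer encoded by the given SMILES.

**Route**

Step 1
Reactants: 1 2-(furan-2-yl)acetic acid; 2 (R)-4-benzyloxazolidin-2-one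
Product: 4 (R)-4-benzyl-3-[2-(furan-2-yl)acetyl]oxazolidin-2-one, via mixed pivalic anhydride 3 (not isolated)
Conditions: PivCl, Et3N, THF, −20 to 0 °C; then 2, LiCl, 0 °C to rt
Reagents that add atoms: pivaloyl chloride, CC(C)(C)C(=O)Cl (its atoms stay only in intermediate 3)
Why: Mixed-anhydride N-acylation of the oxazolidinone is mild enough for the acid-sensitive furan, and no stereocentre is formed or touched.

Step 2
Reactants: 4 (R)-4-benzyl-3-[2-(furan-2-yl)acetyl]oxazolidin-2-one; 5 3,4-dimethoxybenzaldehyde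
Product: 8 (R)-4-benzyl-3-[(2S,3R)-3-(3,4-dimethoxyphenyl)-2-(furan-2-yl)-3-hydroxypropanoyl]oxazolidin-2-one, via boron enolate 6 (not isolated), via boron aldolate 7 (not isolated)
Conditions: n-Bu2BOTf (1.1 equiv), i-Pr2NEt (1.3 equiv), CH2Cl2, −78 to 0 °C; then 5, −78 to 0 °C; then pH 7 buffer, MeOH, 30% H2O2, 0 °C
Reagents that add atoms: dibutylboron triflate, CCCCB(CCCC)OS(=O)(=O)C(F)(F)F (boron and butyl groups stay only in intermediates 6 and 7)
Why: Evans syn-aldol reaction, in which the Z boron enolate 6 reacts through a chair Zimmerman–Traxler transition state on the face away from the benzyl group of the (R)-auxiliary, setting both new stereocentres (2S,3R, syn) that become C3 and C2 of the target.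

Step 3
Reactants: 8 (R)-4-benzyl-3-[(2S,3R)-3-(3,4-dimethoxyphenyl)-2-(furan-2-yl)-3-hydroxypropanoyl]oxazolidin-2-one
Product: 9 (1R,2S)-1-(3,4-dimethoxyphenyl)-2-(furan-2-yl)propane-1,3-diol
Conditions: LiBH4 (2 equiv), MeOH (1.1 equiv), THF, 0 °C
Reagents that add atoms: none
Why: Reductive cleavage of the imide by hydride attack at the exocyclic carbonyl releases the auxiliary and gives the 1,3-diol, cold enough to avoid retro-aldol or epimerisation of the α-furyl centre.

Step 4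
Reactants: 9 (1R,2S)-1-(3,4-dimethoxyphenyl)-2-(furan-2-yl)propane-1,3-diol
Product: 10 (1R,2S)-1-(3,4-dimethoxyphenyl)-2-(furan-2-yl)-3-[(triisopropylsilyl)oxy]propan-1-ol
Conditions: TIPSCl (1.05 equiv), imidazole, DMF, 0 °C
Reagents that add atoms: triisopropylsilyl chloride, CC(C)[Si](Cl)(C(C)C)C(C)C
Why: Silylation with a bulky silyl chloride selects the primary over the hindered secondary benzylic hydroxyl, and this silyl group resists base-induced migration, survives n-BuLi and has no aryl C–H that would interfere with the later borylation.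

Step 5
Reactants: 10 (1R,2S)-1-(3,4-dimethoxyphenyl)-2-(furan-2-yl)-3-[(triisopropylsilyl)oxy]propan-1-ol
Product: 14 {[(2S,3R)-3-(3,4-dimethoxyphenyl)-3-(ethynyloxy)-2-(furan-2-yl)propyl]oxy}triisopropylsilane, via dichlorovinyl ether 11 (not isolated), via chloroethynyl ether 12 (not isolated), via lithium acetylide 13 (not isolated)
Conditions: KH (1.5 equiv), THF, 0 °C; Cl2C=CHCl (1.1 equiv), −40 °C to rt; then n-BuLi (2.5 equiv), −78 to −40 °C; MeOH, −78 °C; kept below 0 °C and used at once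
Reagents that add atoms: trichloroethylene, ClC=C(Cl)Cl; n-butyllithium, [Li]CCCC (lithium stays only in intermediate 13)
Why: Dichlorovinyl ether route to alkynyl ethers, in which the potassium alkoxide adds anti to dichloroacetylene formed in the flask, n-BuLi then eliminates HCl and exchanges the remaining chlorine to give acetylide 13, and cold protonation gives the ynol ether with the benzylic C–O bond never broken, so configuration is retained.

Step 6
Reactants: 14 {[(2S,3R)-3-(3,4-dimethoxyphenyl)-3-(ethynyloxy)-2-(furan-2-yl)propyl]oxy}triisopropylsilane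
Product: 16 (2R,3S)-2-(3,4-dimethoxyphenyl)-3-{[(triisopropylsilyl)oxy]methyl}-2,3-dihydrobenzofuran-7-ol, via arene oxide 15 (not isolated)
Conditions: Ph3PAuNTf2 (3 mol %), 4 Å MS, CH2Cl2, 0 °C to rt
Reagents that add atoms: none
Why: Gold-catalysed intramolecular furan–yne phenol synthesis (Hashmi phenol synthesis), in which furan C2 attacks the gold-activated ynol ether 5-exo at its oxygen-bearing carbon, the furan ring opens and recloses to arene oxide 15, and O1-assisted opening of 15 at C6 leaves the former furan oxygen as the C7 phenol, so the benzene ring and the dihydrofuran ring form together and the preset C2 and C3 centres are carried unchanged into the trans ring.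

Step 7
Reactants: 16 (2R,3S)-2-(3,4-dimethoxyphenyl)-3-{[(triisopropylsilyl)oxy]methyl}-2,3-dihydrobenzofuran-7-ol
Product: 17 {[(2R,3S)-2-(3,4-dimethoxyphenyl)-7-methoxy-2,3-dihydrobenzofuran-3-yl]methoxy}triisopropylsilane
Conditions: MeI, K2CO3, acetone, 50 °C
Reagents that add atoms: iodomethane, CI
Why: Williamson O-methylation of the only acidic hydroxyl, which neither the silyl ether nor the stereocentres can respond to.

Step 8
Reactants: 17 {[(2R,3S)-2-(3,4-dimethoxyphenyl)-7-methoxy-2,3-dihydrobenzofuran-3-yl]methoxy}triisopropylsilane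
Product: 18 {[(2R,3S)-2-(3,4-dimethoxyphenyl)-7-methoxy-5-(4,4,5,5-tetramethyl-1,3,2-dioxaborolan-2-yl)-2,3-dihydrobenzofuran-3-yl]methoxy}triisopropylsilane
Conditions: [Ir(OMe)(cod)]2 (1.5 mol %), 4,4'-di-tert-butyl-2,2'-bipyridine (3 mol %), B2pin2 (1.0 equiv), THF, 80 °C
Reagents that add atoms: bis(pinacolato)diboron, CC1(C)OB(OC1(C)C)B1OC(C)(C)C(C)(C)O1
Why: Iridium-catalysed aromatic C–H borylation is sterically controlled, and C5–H is the only aryl C–H in the molecule with no ortho substituent (C4–H, C6–H and all three veratryl C–H bonds have one).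

Step 9
Reactants: 18 {[(2R,3S)-2-(3,4-dimethoxyphenyl)-7-methoxy-5-(4,4,5,5-tetramethyl-1,3,2-dioxaborolan-2-yl)-2,3-dihydrobenzofuran-3-yl]methoxy}triisopropylsilane
Product: 20 (E)-3-[(2R,3S)-2-(3,4-dimethoxyphenyl)-3-(hydroxymethyl)-7-methoxy-2,3-dihydrobenzofuran-5-yl]acrylaldehyde, via silyl enal 19 (not isolated)
Conditions: Pd(OAc)2 (5 mol %), 2,9-dimethyl-1,10-phenanthroline (6 mol %), p-benzoquinone (1.2 equiv), acrolein (3 equiv), MeCN–H2O 9:1, 40 °C; then 48% aq HF, 0 °C to rt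
Reagents that add atoms: acrolein, C=CC=O
Why: Oxidative Heck (boron Heck) reaction, in which the aryl group is transferred to divalent palladium, acrolein inserts and β-hydride elimination gives the E enal while p-benzoquinone reoxidises zerovalent palladium, after which aqueous HF cleaves the Si–O bond to free the primary alcohol.

**Compound list**

1 | 2-(furan-2-yl)acetic acid | OC(=O)Cc1ccco1 | starting material
2 | (R)-4-benzyloxazolidin-2-one | O=C1N[C@H](Cc2ccccc2)CO1 | starting material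
3 | 2-(furan-2-yl)acetic pivalic anhydride | CC(C)(C)C(=O)OC(=O)Cc1ccco1 | intermediate
4 | (R)-4-benzyl-3-[2-(furan-2-yl)acetyl]oxazolidin-2-one | O=C(Cc1ccco1)N1C(=O)OC[C@H]1Cc1ccccc1 | intermediate
5 | 3,4-dimethoxybenzaldehyde (veratraldehyde) | COc1ccc(C=O)cc1OC | starting material
6 | dibutylboron (Z)-enolate of 4 | CCCCB(CCCC)O/C(=C\c1ccco1)N1C(=O)OC[C@H]1Cc1ccccc1 | intermediate
7 | O-dibutylboron aldolate of 8 | COc1ccc([C@H](OB(CCCC)CCCC)[C@H](C(=O)N2C(=O)OC[C@H]2Cc2ccccc2)c2ccco2)cc1OC | intermediate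
8 | (R)-4-benzyl-3-[(2S,3R)-3-(3,4-dimethoxyphenyl)-2-(furan-2-yl)-3-hydroxypropanoyl]oxazolidin-2-one | COc1ccc([C@H](O)[C@H](C(=O)N2C(=O)OC[C@H]2Cc2ccccc2)c2ccco2)cc1OC | intermediate
9 | (1R,2S)-1-(3,4-dimethoxyphenyl)-2-(furan-2-yl)propane-1,3-diol | COc1ccc([C@H](O)[C@H](CO)c2ccco2)cc1OC | intermediate
10 | (1R,2S)-1-(3,4-dimethoxyphenyl)-2-(furan-2-yl)-3-[(triisopropylsilyl)oxy]propan-1-ol | COc1ccc([C@H](O)[C@H](CO[Si](C(C)C)(C(C)C)C(C)C)c2ccco2)cc1OC | intermediate
11 | {[(2S,3R)-3-{[(E)-1,2-dichloroethenyl]oxy}-3-(3,4-dimethoxyphenyl)-2-(furan-2-yl)propyl]oxy}triisopropylsilane | COc1ccc([C@H](O/C(Cl)=C\Cl)[C@H](CO[Si](C(C)C)(C(C)C)C(C)C)c2ccco2)cc1OC | intermediate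
12 | {[(2S,3R)-3-[(chloroethynyl)oxy]-3-(3,4-dimethoxyphenyl)-2-(furan-2-yl)propyl]oxy}triisopropylsilane | COc1ccc([C@H](OC#CCl)[C@H](CO[Si](C(C)C)(C(C)C)C(C)C)c2ccco2)cc1OC | intermediate
13 | lithium acetylide of 14 | COc1ccc([C@H](OC#C[Li])[C@H](CO[Si](C(C)C)(C(C)C)C(C)C)c2ccco2)cc1OC | intermediate
14 | {[(2S,3R)-3-(3,4-dimethoxyphenyl)-3-(ethynyloxy)-2-(furan-2-yl)propyl]oxy}triisopropylsilane | COc1ccc([C@H](OC#C)[C@H](CO[Si](C(C)C)(C(C)C)C(C)C)c2ccco2)cc1OC | intermediate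
15 | 6,7-epoxy-6,7-dihydro (arene oxide) form of 16, (2R,3S), epoxide face not defined (both faces give 16) | COc1ccc([C@@H]2OC3=C(C=CC4OC34)[C@H]2CO[Si](C(C)C)(C(C)C)C(C)C)cc1OC | intermediate
16 | (2R,3S)-2-(3,4-dimethoxyphenyl)-3-{[(triisopropylsilyl)oxy]methyl}-2,3-dihydrobenzofuran-7-ol | COc1ccc([C@@H]2Oc3c(O)cccc3[C@H]2CO[Si](C(C)C)(C(C)C)C(C)C)cc1OC | intermediate
17 | {[(2R,3S)-2-(3,4-dimethoxyphenyl)-7-methoxy-2,3-dihydrobenzofuran-3-yl]methoxy}triisopropylsilane | COc1ccc([C@@H]2Oc3c(OC)cccc3[C@H]2CO[Si](C(C)C)(C(C)C)C(C)C)cc1OC | intermediate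
18 | {[(2R,3S)-2-(3,4-dimethoxyphenyl)-7-methoxy-5-(4,4,5,5-tetramethyl-1,3,2-dioxaborolan-2-yl)-2,3-dihydrobenzofuran-3-yl]methoxy}triisopropylsilane | COc1ccc([C@@H]2Oc3c(OC)cc(B4OC(C)(C)C(C)(C)O4)cc3[C@H]2CO[Si](C(C)C)(C(C)C)C(C)C)cc1OC | intermediate
19 | (E)-3-[(2R,3S)-2-(3,4-dimethoxyphenyl)-7-methoxy-3-{[(triisopropylsilyl)oxy]methyl}-2,3-dihydrobenzofuran-5-yl]acrylaldehyde | COc1ccc([C@@H]2Oc3c(OC)cc(/C=C/C=O)cc3[C@H]2CO[Si](C(C)C)(C(C)C)C(C)C)cc1OC | intermediate
20 | 4-O-methylbalanophonin, (E)-3-[(2R,3S)-2-(3,4-dimethoxyphenyl)-3-(hydroxymethyl)-7-methoxy-2,3-dihydrobenzofuran-5-yl]acrylaldehyde | COc1ccc([C@@H]2Oc3c(OC)cc(/C=C/C=O)cc3[C@H]2CO)cc1OC | target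

**Step count and risk**

Total steps: 9. Longest linear sequence: 9 (from 1 to 20; 2 and 5 are bought).

The three steps most likely to fail are 6, 5 and 9.

Step 6 (gold benzannulation). The ynol ether could instead be hydrated, rearrange through its benzylic position, or be attacked by the veratryl ring. The fallback sets out from 2 and 5 and comes back at 17, building the dihydrofuran on a ready-made benzene ring. Bought 2-[2-(benzyloxy)-3-methoxyphenyl]acetic acid F3 is N-acylated onto 2 as in step 1 to give (R)-4-benzyl-3-{2-[2-(benzyloxy)-3-methoxyphenyl]acetyl}oxazolidin-2-one F4. An Evans syn-aldol with 5 as in step 2 gives (R)-4-benzyl-3-[(2R,3R)-2-[2-(benzyloxy)-3-methoxyphenyl]-3-(3,4-dimethoxyphenyl)-3-hydroxypropanoyl]oxazolidin-2-one F5. LiBH4 gives (1R,2S)-2-[2-(benzyloxy)-3-methoxyphenyl]-1-(3,4-dimethoxyphenyl)propane-1,3-diol F6. TIPSCl and imidazole give (1R,2S)-2-[2-(benzyloxy)-3-methoxyphenyl]-1-(3,4-dimethoxyphenyl)-3-[(triisopropylsilyl)oxy]propan-1-ol F7. Hydrogenolysis (H2, Pd/C, EtOAc) gives (1R,2S)-1-(3,4-dimethoxyphenyl)-2-(2-hydroxy-3-methoxyphenyl)-3-[(triisopropylsilyl)oxy]propan-1-ol F8. BF3·OEt2 (CH2Cl2, −40 °C) then ionises the electron-rich benzylic alcohol and the phenol closes the ring anti to the C3 substituent. C3 comes from the aldol and C2 is set trans in this SN1 closure, giving 17.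

Step 5 (ynol ether formation). The hindered potassium alkoxide may add poorly, or n-BuLi may attack elsewhere. The fallback sets out from 10 and comes back at 14, building the alkyne from two one-carbon units on a neutral ester. Formylation of 10 (acetic formic anhydride, pyridine) gives (1R,2S)-1-(3,4-dimethoxyphenyl)-2-(furan-2-yl)-3-[(triisopropylsilyl)oxy]propyl formate F1. Dibromomethylenation of the formate carbonyl (CBr4, PPh3, CH2Cl2, 0 °C) gives {[(2S,3R)-3-[(2,2-dibromoethenyl)oxy]-3-(3,4-dimethoxyphenyl)-2-(furan-2-yl)propyl]oxy}triisopropylsilane F2. n-BuLi (2 equiv, THF, −78 °C) converts F2 by bromine–lithium exchange and elimination into acetylide 13, and a methanol quench gives 14.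

Step 9 (oxidative Heck on a pinacol boronate with acrolein). Transfer of the aryl group from the pinacol ester may be slow, and acrolein may polymerise. The fallback sets out from 18 and comes back at 19, replacing the Heck step by cross-coupling and redox adjustment. Suzuki–Miyaura coupling of 18 with ethyl (E)-3-iodoacrylate (Pd(dppf)Cl2, K3PO4, dioxane–H2O, 60 °C) gives ethyl (E)-3-[(2R,3S)-2-(3,4-dimethoxyphenyl)-7-methoxy-3-{[(triisopropylsilyl)oxy]methyl}-2,3-dihydrobenzofuran-5-yl]acrylate F9. i-Bu2AlH (CH2Cl2, −78 °C) gives (E)-3-[(2R,3S)-2-(3,4-dimethoxyphenyl)-7-methoxy-3-{[(triisopropylsilyl)oxy]methyl}-2,3-dihydrobenzofuran-5-yl]prop-2-en-1-ol F10. MnO2 (CH2Cl2, rt) gives 19, which is desilylated with aqueous HF as in the second stage of step 9.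

**Further compounds**

F1 | step 5 | (1R,2S)-1-(3,4-dimethoxyphenyl)-2-(furan-2-yl)-3-[(triisopropylsilyl)oxy]propyl formate | COc1ccc([C@H](OC=O)[C@H](CO[Si](C(C)C)(C(C)C)C(C)C)c2ccco2)cc1OC
F2 | step 5 | {[(2S,3R)-3-[(2,2-dibromoethenyl)oxy]-3-(3,4-dimethoxyphenyl)-2-(furan-2-yl)propyl]oxy}triisopropylsilane | COc1ccc([C@H](OC=C(Br)Br)[C@H](CO[Si](C(C)C)(C(C)C)C(C)C)c2ccco2)cc1OC
F3 | step 6 | 2-[2-(benzyloxy)-3-methoxyphenyl]acetic acid | COc1cccc(CC(=O)O)c1OCc1ccccc1
F4 | step 6 | (R)-4-benzyl-3-{2-[2-(benzyloxy)-3-methoxyphenyl]acetyl}oxazolidin-2-one | COc1cccc(CC(=O)N2C(=O)OC[C@H]2Cc2ccccc2)c1OCc1ccccc1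
F5 | step 6 | (R)-4-benzyl-3-[(2R,3R)-2-[2-(benzyloxy)-3-methoxyphenyl]-3-(3,4-dimethoxyphenyl)-3-hydroxypropanoyl]oxazolidin-2-one | COc1ccc([C@H](O)[C@H](C(=O)N2C(=O)OC[C@H]2Cc2ccccc2)c2cccc(OC)c2OCc2ccccc2)cc1OC
F6 | step 6 | (1R,2S)-2-[2-(benzyloxy)-3-methoxyphenyl]-1-(3,4-dimethoxyphenyl)propane-1,3-diol | COc1ccc([C@H](O)[C@H](CO)c2cccc(OC)c2OCc2ccccc2)cc1OC
F7 | step 6 | (1R,2S)-2-[2-(benzyloxy)-3-methoxyphenyl]-1-(3,4-dimethoxyphenyl)-3-[(triisopropylsilyl)oxy]propan-1-ol | COc1ccc([C@H](O)[C@H](CO[Si](C(C)C)(C(C)C)C(C)C)c2cccc(OC)c2OCc2ccccc2)cc1OC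
F8 | step 6 | (1R,2S)-1-(3,4-dimethoxyphenyl)-2-(2-hydroxy-3-methoxyphenyl)-3-[(triisopropylsilyl)oxy]propan-1-ol | COc1ccc([C@H](O)[C@H](CO[Si](C(C)C)(C(C)C)C(C)C)c2cccc(OC)c2O)cc1OC
F9 | step 9 | ethyl (E)-3-[(2R,3S)-2-(3,4-dimethoxyphenyl)-7-methoxy-3-{[(triisopropylsilyl)oxy]methyl}-2,3-dihydrobenzofuran-5-yl]acrylate | COc1ccc([C@@H]2Oc3c(OC)cc(/C=C/C(=O)OCC)cc3[C@H]2CO[Si](C(C)C)(C(C)C)C(C)C)cc1OC
F10 | step 9 | (E)-3-[(2R,3S)-2-(3,4-dimethoxyphenyl)-7-methoxy-3-{[(triisopropylsilyl)oxy]methyl}-2,3-dihydrobenzofuran-5-yl]prop-2-en-1-ol | COc1ccc([C@@H]2Oc3c(OC)cc(/C=C/CO)cc3[C@H]2CO[Si](C(C)C)(C(C)C)C(C)C)cc1OC
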